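The numbers in the tables are calculated on assumed constants; scatter was added.

Amounts first: at the last reading of Thursday's run, L and Z together hold 95.9% of the charge, and Q and X hold 3.10%. So I reckon with L and Z exchanging and treat the rest as a small correction.

in all of them: L 1.3 M
- Wednesday's: E 1.17 M; the very flask that is asked about, followed so far
- Thursday's: E 0.58 M; run made earlier
- flask: E 1.17 M; time 25 h

| run | time / h | Z / % | L / % | Q / % | X / % |
|---|---|---|---|---|---|
| Wednesday's | 0.333 | 1.0 | 98.9 | 0.2 | 0.7 |
| Wednesday's | 0.500 | 1.2 | 98.1 | 1.4 | 0 |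
| Wednesday's | 0.833 | 3.6 | 96.6 | 0 | 0 |
| Wednesday's | 1.33 | 3.4 | 93.9 | 0 | 0 |
| Wednesday's | 2.00 | 5.8 | 91.0 | 0 | 0.1 |
| Wednesday's | 3.00 | 9.9 | 88.3 | 0 | 0.5 |
| Wednesday's | 5.00 | 13.6 | 86.2 | 0.1 | 0.5 |
| Thursday's | 0.833 | 2.6 | 98.0 | 0 | 0 |
| Thursday's | 1.33 | 5.6 | 95.0 | 0 | 1.0 |
| Thursday's | 2.00 | 8.1 | 93.1 | 0.7 | 0 |
| Thursday's | 3.00 | 8.9 | 89.0 | 0 | 0 |
| Thursday's | 4.00 | 14.7 | 87.1 | 0 | 0 |
| Thursday's | 6.00 | 18.9 | 81.5 | 0 | 1.3 |
| Thursday's | 10.0 | 22.7 | 73.2 | 1.3 | 1.8 |

(scatter of a reading: 1 percentage point)

1. the species that holds most of what was charged as L, at 25 h (X / L / Z / Q)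
2. the largest share itself, whichever of these holds it, in percent of the L charged

- a species is counted by the L in it: one X counts as two
- a reading or a percentage of Q counts all its forms, free or not

*How fast does L leave?* The minus logarithm of L's share, divided by time, reads 0.0415 h⁻¹ at Wednesday's second-last reading and 0.0345 h⁻¹ at Thursday's third-last. Wednesday's run has twice the E, yet its constant is less than twice Thursday's. So I take the mean, 0.0380 h⁻¹, first order in [L].

*Can that simply be extended to the asked time?* No. Over Thursday's last two readings L falls 0.0207 h⁻¹ of the charge, but 0.0380 h⁻¹ on the mean L there predicts 0.0294 h⁻¹, which is faster. I read the gap as Z returning to L; divided by the mean Z, it gives a return constant of 0.0416 h⁻¹.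

*What follows for the flask?* The balance share, the equilibrium share of L where going and returning match, is the return constant over the sum of both: 52.2%. L relaxes towards it at the sum of the constants, so my reckoning gives 58.8% at 25 h. That is more than the remainder, so L holds most.

*And the weak spot?* Q and X draw on the pair and the reckoning leaves them out, so I expect my figure to be somewhat high.

The forecast says L at 83%, “L still dominates”, close to the last Wednesday reading of L, 86.2%, taken over.

The flask gives L at 55.0%.

    2 Z → X (k = 0.0320 M⁻¹ h⁻¹)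
    G ⇌ Q, rate k2*(cs2 - [Q]) while solid is left; crystals form when [Q] > cs2 (solubility = 0.780 M, k = 2.00 h⁻¹)
    Z + J ⇌ Q (K = 0.400 M⁻¹, k = 0.0360 M⁻¹ h⁻¹)
    L ⇌ Z (K = 0.810, k = 0.0390 h⁻¹)
    E → J (k = 0.140 h⁻¹)

My figure stands 3.8 percentage points above that, while Q and X together hold 18.3% at 25.0 h. The neighbouring flask is the same flask read at 4.0 d. There the relaxation term has died away, so the reckoning gives 52.2%, the balance share itself. That neighbouring flask shows L at 28.7% and Z at 19.6%, so L's share within the pair is 59.4%. Q stands at 8.72%, and X, now holding most, at 43.0%.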